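**Retrosynthetic overview**

1. Numbering: the target is (1S,4R,6S)-4-hexadecyl-4,6-dimethyl-2,3,7-trioxabicyclo[4.3.0]nonan-8-one, with dioxane ring C1H–O2–O3–C4(Me)(chain C1'–C16')–C5H2–C6(Me), lactone ring C6–O7–C8(=O)–C9H2–C1, and the chain numbered outward from C4.
2. End game: diimide saturates a C9'=C10' alkene; before that the 1,2-dioxane (second ring) is closed by 6-exo peroxy-Michael addition of a C4 hydroperoxide onto a butenolide (first ring); the hydroperoxide comes from Co–H hydrogen-atom transfer/O2 at a C4 methylidene.
3. Key disconnection: chain bond C9'–C10', made as C=C by cross-metathesis of the C18 butenolide triene 9 with oct-1-ene. The enabling feature is that this bond lies in the unbranched polymethylene chain, eight CH2 groups from ring carbon C4, so it can be carried as an isolated 1,2-disubstituted alkene that the HAT peroxidation ignores and diimide removes without touching O2–O3.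
4. C6 (S) comes from a Cu(II)–bis(oxazoline) Mukaiyama aldol of the enolsilane of dodec-11-en-2-one (from undec-10-enoic acid) with methyl pyruvate; C1 (S) follows from the cis ring fusion; C4 is obtained by separation of epimers.
5. Ring order: butenolide (step 6), then 1,2-dioxane (step 9).

Key step: step 7

Remark: C4 arises from an acyclic tertiary radical flanked by CH3 and an n-alkyl arm, so no induction is claimed there; both C4 epimers are expected and the (4R)-compound is secured by separating the bicyclic diastereomers in step 9.

**Route**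

Step 1
Reactants: 1 undec-10-enoic acid
Product: 2 dodec-11-en-2-one
Conditions: MeLi (2.2 equiv), Et2O, 0 °C to rt; inverse quench into cold 1 M HCl
Reagents that add atoms: methyllithium [Li]C
Why: Addition of an organolithium to a lithium carboxylate stops at the dilithio gem-diolate, which gives the methyl ketone on hydrolysis (carboxylic acid to methyl ketone synthesis); no stereocenter is involved.

Step 2
Reactants: 2 dodec-11-en-2-one
Product: 3 2-[(trimethylsilyl)oxy]dodeca-1,11-diene
Conditions: LDA (1.05 equiv), THF, −78 °C; TMSCl, −78 to 0 °C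
Reagents that add atoms: chlorotrimethylsilane C[Si](C)(C)Cl
Why: Kinetic deprotonation of the methyl ketone on its CH3 side by the hindered amide and O-silylation of the enolate should give the terminal enolsilane (kinetic enolate trapping).

Step 3
Reactants: 3 2-[(trimethylsilyl)oxy]dodeca-1,11-diene; 4 methyl pyruvate
Product: 5 methyl (2S)-2-methyl-4-oxo-2-[(trimethylsilyl)oxy]tetradec-13-enoate
Conditions: [Cu((S,S)-t-Bu-box)](OTf)2 (10 mol %), THF, −78 °C; filtration through Et3N-deactivated silica
Reagents that add atoms: none
Why: Catalytic enantioselective Mukaiyama aldol addition to a pyruvate ester: the pyruvate chelates the square-planar Cu(II)–bis(oxazoline) through both carbonyls, a tert-butyl group screens the re face of the ketone, and si-face attack by the enolsilane sets the (S)-tertiary carbinol (the later C6) with silyl transfer to the new oxygen.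

Step 4
Reactants: 5 methyl (2S)-2-methyl-4-oxo-2-[(trimethylsilyl)oxy]tetradec-13-enoate
Product: 6 methyl (2S)-2-methyl-4-methylidene-2-[(trimethylsilyl)oxy]tetradec-13-enoate
Conditions: Ph3PCH3Br, KHMDS, THF, 0 °C; then 5, 0 °C to rt
Reagents that add atoms: methylidenetriphenylphosphorane C=P(c1ccccc1)(c1ccccc1)c1ccccc1
Why: Wittig methylenation, in which the ylide should add to the ketone much faster than to the hindered α-quaternary ester, while the silyl ether blocks retro-aldol cleavage; the stereocenter is not touched.

Step 5
Reactants: 6 methyl (2S)-2-methyl-4-methylidene-2-[(trimethylsilyl)oxy]tetradec-13-enoate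
Product: 7 (2S)-2-methyl-4-methylidene-2-[(trimethylsilyl)oxy]tetradec-13-enal
Conditions: DIBAL-H (1.15 equiv), CH2Cl2, −78 °C; MeOH, then aq. Rochelle salt
Reagents that add atoms: none
Why: Partial reduction of an α-silyloxy ester with DIBAL-H, whose tetrahedral aluminium hemiacetal is stable at −78 °C and releases the aldehyde only on work-up; the quaternary α-carbon cannot epimerise and the alkenes are inert.

Step 6
Reactants: 7 (2S)-2-methyl-4-methylidene-2-[(trimethylsilyl)oxy]tetradec-13-enal
Product: 9 (S)-5-methyl-5-(2-methylidenedodec-11-en-1-yl)furan-2(5H)-one, via Z-enoate silyl ether 8 (not isolated)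
Conditions: (CF3CH2O)2P(O)CH2CO2Me, KHMDS, 18-crown-6, THF, −78 °C; then 1 M aq. HCl, THF, rt
Reagents that add atoms: methyl bis(2,2,2-trifluoroethyl)phosphonoacetate COC(=O)CP(=O)(OCC(F)(F)F)OCC(F)(F)F
Why: Still–Gennari olefination should give the Z-enoate, and acid then removes the trimethylsilyl group so that the tertiary hydroxyl lactonises onto the cis ester to the butenolide (first ring); the carbinol configuration is carried over unchanged.

Step 7
Reactants: 9 (S)-5-methyl-5-(2-methylidenedodec-11-en-1-yl)furan-2(5H)-one; 10 oct-1-ene
Product: 11 (S)-5-methyl-5-(2-methylideneoctadec-11-en-1-yl)furan-2(5H)-one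
Conditions: Grubbs II (3 mol %), oct-1-ene (8 equiv), 1,4-benzoquinone (10 mol %), CH2Cl2, 40 °C, Ar sparge; stopped when 9 is consumed
Reagents that add atoms: none
Why: Olefin cross-metathesis by the Chauvin mechanism: the Ru alkylidene exchanges the =CH2 ends of the terminal alkene of 9 and of oct-1-ene through ruthenacyclobutanes, ethene leaves, and the C9'=C10' bond that completes the C24 skeleton is formed. The closest known reaction type is cross-metathesis of two type I terminal alkenes with one partner in excess. No ring is closed and no stereocenter is formed; the E/Z geometry of the new alkene is irrelevant because step 10 saturates it, and the quaternary carbinol carbon is not touched. The step needs site selectivity among three C=C bonds and cross- over homo-coupling: the 1,1-disubstituted methylidene (type III, flanked by a CH2 on a quaternary carbon) and the conjugated ring alkene next to the quaternary carbon (type IV) should not compete within the short reaction time, and the excess of oct-1-ene, whose dimer tetradec-7-ene is also a heptylidene donor, should drive 9 to the cross product. Benzoquinone is added to suppress Ru–H migration of the terminal double bond, which would shorten the chain.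

Step 8
Reactants: 11 (S)-5-methyl-5-(2-methylideneoctadec-11-en-1-yl)furan-2(5H)-one
Product: 12 (5S)-5-methyl-5-[2-methyl-2-(triethylsilylperoxy)octadec-11-en-1-yl]furan-2(5H)-one
Conditions: Co(thd)2 (10 mol %), O2 (1 atm), Et3SiH (2 equiv), ClCH2CH2Cl, rt
Reagents that add atoms: dioxygen O=O; triethylsilane CC[SiH](CC)CC
Why: Mukaiyama–Isayama hydroperoxysilylation: Markovnikov hydrogen-atom transfer from a cobalt hydride to the CH2 end of the 1,1-disubstituted alkene gives the tertiary radical, which traps O2 and is silylated, on the substrate class (5-(2-methylidenealkyl)butenolides) for which this reaction is established and much faster than at the 1,2-disubstituted chain alkene or the electron-poor ring alkene; the new peroxide-bearing center (the later C4) forms without facial bias.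

Step 9
Reactants: 12 (5S)-5-methyl-5-[2-methyl-2-(triethylsilylperoxy)octadec-11-en-1-yl]furan-2(5H)-one
Product: 14 (1S,4R,6S)-4-(hexadec-9-en-1-yl)-4,6-dimethyl-2,3,7-trioxabicyclo[4.3.0]nonan-8-one, via hydroperoxide 13 (not isolated)
Conditions: (i) conc. HCl (cat.), MeOH, 0 °C; (ii) Et2NH, CF3CH2OH, rt; SiO2 chromatography
Reagents that add atoms: none
Why: Acidic methanolysis frees the hydroperoxide, which under amine catalysis adds 6-exo-trig to the butenolide β-carbon (intramolecular oxa-Michael reaction, second ring): the CH2 tether on the quaternary carbon allows only the cis-fused bicycle, so C1 is set as S by C6, while C4 is sorted here by chromatography of the two bicyclic diastereomers (or after step 10 if the E/Z isomers blur the separation).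

Step 10
Reactants: 14 (1S,4R,6S)-4-(hexadec-9-en-1-yl)-4,6-dimethyl-2,3,7-trioxabicyclo[4.3.0]nonan-8-one
Product: 15 (1S,4R,6S)-4-hexadecyl-4,6-dimethyl-2,3,7-trioxabicyclo[4.3.0]nonan-8-one
Conditions: KO2CN=NCO2K (excess, in portions), AcOH, MeOH/CH2Cl2, 0 °C to rt
Reagents that add atoms: none
Why: Diimide reduction transfers H2 in a concerted syn fashion to the non-polar chain C=C of either geometry and should leave the O–O bond and the lactone untouched, as is usual for peroxides; no stereocenter is affected.

**Compound list**

1 | undec-10-enoic acid | C=CCCCCCCCCC(=O)O | starting material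
2 | dodec-11-en-2-one | CC(=O)CCCCCCCCC=C | intermediate
3 | 2-[(trimethylsilyl)oxy]dodeca-1,11-diene | C=C(O[Si](C)(C)C)CCCCCCCCC=C | intermediate
4 | methyl pyruvate | CC(=O)C(=O)OC | starting material
5 | methyl (2S)-2-methyl-4-oxo-2-[(trimethylsilyl)oxy]tetradec-13-enoate | COC(=O)[C@@](C)(O[Si](C)(C)C)CC(=O)CCCCCCCCC=C | intermediate
6 | methyl (2S)-2-methyl-4-methylidene-2-[(trimethylsilyl)oxy]tetradec-13-enoate | COC(=O)[C@@](C)(O[Si](C)(C)C)CC(=C)CCCCCCCCC=C | intermediate
7 | (2S)-2-methyl-4-methylidene-2-[(trimethylsilyl)oxy]tetradec-13-enal | O=C[C@@](C)(O[Si](C)(C)C)CC(=C)CCCCCCCCC=C | intermediate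
8 | methyl (2Z,4S)-4-methyl-6-methylidene-4-[(trimethylsilyl)oxy]hexadeca-2,15-dienoate (not isolated) | COC(=O)/C=C\[C@@](C)(O[Si](C)(C)C)CC(=C)CCCCCCCCC=C | intermediate
9 | (S)-5-methyl-5-(2-methylidenedodec-11-en-1-yl)furan-2(5H)-one | C[C@@]1(CC(=C)CCCCCCCCC=C)OC(=O)C=C1 | intermediate
10 | oct-1-ene | C=CCCCCCC | starting material
11 | (S)-5-methyl-5-(2-methylideneoctadec-11-en-1-yl)furan-2(5H)-one (E/Z mixture at the chain alkene, geometry left open because step 10 erases it) | C[C@@]1(CC(=C)CCCCCCCCC=CCCCCCC)OC(=O)C=C1 | intermediate
12 | (5S)-5-methyl-5-[2-methyl-2-(triethylsilylperoxy)octadec-11-en-1-yl]furan-2(5H)-one (both epimers at the peroxide carbon, E/Z) | C[C@@]1(CC(C)(OO[Si](CC)(CC)CC)CCCCCCCCC=CCCCCCC)OC(=O)C=C1 | intermediate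
13 | (5S)-5-(2-hydroperoxy-2-methyloctadec-11-en-1-yl)-5-methylfuran-2(5H)-one (both epimers, E/Z; not isolated) | C[C@@]1(CC(C)(OO)CCCCCCCCC=CCCCCCC)OC(=O)C=C1 | intermediate
14 | (1S,4R,6S)-4-(hexadec-9-en-1-yl)-4,6-dimethyl-2,3,7-trioxabicyclo[4.3.0]nonan-8-one (E/Z) | CCCCCCC=CCCCCCCCC[C@]1(C)C[C@]2(C)OC(=O)C[C@@H]2OO1 | intermediate
15 | (1S,4R,6S)-4-hexadecyl-4,6-dimethyl-2,3,7-trioxabicyclo[4.3.0]nonan-8-one | CCCCCCCCCCCCCCCC[C@]1(C)C[C@]2(C)OC(=O)C[C@@H]2OO1 | target

**Count and risks**

Total step count: 10. Longest linear sequence: 10 steps, from undec-10-enoic acid.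

Step 8. What may go wrong: hydrogen-atom transfer is not confined to the methylidene (attack on the C9'=C10' alkene or conjugate reduction of the butenolide), and the cobalt peroxide collapses reductively to the tertiary alcohol. Fallback: an ionic Markovnikov perhydration replaces the radical step. Compound 11 is treated with 50% aqueous H2O2 and catalytic H2SO4 at 0 °C; only the 1,1-disubstituted alkene can give a tertiary cation, which H2O2 captures to give hydroperoxide 13 directly. The route is re-entered at 13, at the amine stage of step 9. No new compound is made (F0).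

Step 7. What may go wrong: loss of site selectivity (metathesis at the methylidene), Ru–H migration of the terminal double bond before coupling, or a homodimer of 9 that does not re-enter the cycle. Fallback: the same C9'=C10' bond is built by a Wittig reaction before any other alkene exists. Ozonolysis of 2 (O3, CH2Cl2, −78 °C; Me2S) gives 10-oxoundecanal F1. Heptylidenetriphenylphosphorane (from heptyltriphenylphosphonium bromide and NaHMDS, THF, −78 °C, aldehyde-selective) converts it into (Z)-octadec-11-en-2-one F2. Steps 2 to 6, applied unchanged, then give the enolsilane (Z)-2-[(trimethylsilyl)oxy]octadeca-1,11-diene F3, the aldol silyl ether F4, the methylidene ester F5, the aldehyde F6 and, through the dienoate F7, compound 11 as Z-rich material, where the route continues with step 8.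

Step 6. What may go wrong: erosion of Z-selectivity at the hindered α-quaternary aldehyde (the E-enoate cannot lactonise), or incomplete lactonisation. Fallback: the butenolide is closed by an intramolecular Wittig reaction, whose geometry is fixed by the ring. From 6, LiAlH4 (Et2O, 0 °C; 1 M HCl work-up) gives (2S)-2-methyl-4-methylidenetetradec-13-ene-1,2-diol F8. Parikh–Doering oxidation (SO3·pyridine, DMSO, iPr2NEt) of the primary alcohol alone gives the hydroxy aldehyde F9. Ph3P=C=C=O (toluene, 90 °C) acylates the tertiary alcohol to the phosphoranylidene ester F10, which cyclises to 9.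

**Further compounds**

F0 | step 8 | none | none
F1 | step 7 | 10-oxoundecanal | CC(=O)CCCCCCCCC=O
F2 | step 7 | (Z)-octadec-11-en-2-one | CC(=O)CCCCCCCC/C=C\CCCCCC
F3 | step 7 | (Z)-2-[(trimethylsilyl)oxy]octadeca-1,11-diene | C=C(O[Si](C)(C)C)CCCCCCCC/C=C\CCCCCC
F4 | step 7 | methyl (2S,13Z)-2-methyl-4-oxo-2-[(trimethylsilyl)oxy]icos-13-enoate | COC(=O)[C@@](C)(O[Si](C)(C)C)CC(=O)CCCCCCCC/C=C\CCCCCC
F5 | step 7 | methyl (2S,13Z)-2-methyl-4-methylidene-2-[(trimethylsilyl)oxy]icos-13-enoate | COC(=O)[C@@](C)(O[Si](C)(C)C)CC(=C)CCCCCCCC/C=C\CCCCCC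
F6 | step 7 | (2S,13Z)-2-methyl-4-methylidene-2-[(trimethylsilyl)oxy]icos-13-enal | O=C[C@@](C)(O[Si](C)(C)C)CC(=C)CCCCCCCC/C=C\CCCCCC
F7 | step 7 | methyl (2Z,4S,15Z)-4-methyl-6-methylidene-4-[(trimethylsilyl)oxy]docosa-2,15-dienoate | COC(=O)/C=C\[C@@](C)(O[Si](C)(C)C)CC(=C)CCCCCCCC/C=C\CCCCCC
F8 | step 6 | (2S)-2-methyl-4-methylidenetetradec-13-ene-1,2-diol | OC[C@@](C)(O)CC(=C)CCCCCCCCC=C
F9 | step 6 | (2S)-2-hydroxy-2-methyl-4-methylidenetetradec-13-enal | O=C[C@@](C)(O)CC(=C)CCCCCCCCC=C
F10 | step 6 | (2S)-2-methyl-4-methylidene-1-oxotetradec-13-en-2-yl (triphenylphosphoranylidene)acetate | O=C[C@@](C)(OC(=O)C=P(c1ccccc1)(c1ccccc1)c1ccccc1)CC(=C)CCCCCCCCC=C
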